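The route rests on disconnecting ring C at C4–C4a, the bond between the C4 carbonyl and the ring A carbon that sits ortho to O1 and O5 and para to O7. An intramolecular Friedel–Crafts acylation of an (E)-3-aryloxyacrylic acid forms this bond and closes the pyranone in one operation, with O1, the C2 aryl group and the C3 oxygen already in place. The precursor is a 2-pivaloyloxy-3-aryloxycinnamic acid whose ring A ether carries benzyl groups at the future O5 and O7 and a methoxy group on the second ortho carbon; it is assembled by vinylic substitution of an enol triflate by a phenol. Debenzylation, 7-O-prenylation and pivalate methanolysis finish the synthesis.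

Key step: step 12

Remark: the target (7-O-prenyl-limocitrin) has no stereocentre. In 13–16 the descriptor E means that the carboxyl-derived carbon and the C3 oxygen substituent lie on the same side of the double bond. The single stereocentre of 12 is racemic and is erased in step 9.

Step 1
Reactants: 1 3,5-bis(benzyloxy)phenol
Product: 2 4,6-bis(benzyloxy)-2-hydroxybenzaldehyde
Conditions: MgCl2, Et3N, (CH2O)n, MeCN, reflux
Reagents that add atoms: paraformaldehyde (as formaldehyde), C=O
Why: Magnesium-phenoxide-directed ortho-formylation (Casnati–Skattebøl) delivers formaldehyde inside the magnesium chelate only to a carbon ortho to the hydroxyl; the two ortho carbons of 1 are equivalent and the carbon between the benzyloxy groups is not touched.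

Step 2
Reactants: 2 4,6-bis(benzyloxy)-2-hydroxybenzaldehyde
Product: 3 2,4-bis(benzyloxy)-6-(methoxymethoxy)benzaldehyde
Conditions: MOMCl, iPr2NEt, CH2Cl2, 0 °C → 40 °C
Reagents that add atoms: chloromethyl methyl ether, COCCl
Why: O-Alkylation of the phenol with an α-chloro ether (MOM protection) masks the future O1 as an acetal that cannot migrate and that tolerates peracid, methoxide and MeI.

Step 3
Reactants: 3 2,4-bis(benzyloxy)-6-(methoxymethoxy)benzaldehyde
Product: 5 2,4-bis(benzyloxy)-6-(methoxymethoxy)phenol, via aryl formate 4 (not isolated)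
Conditions: mCPBA, CH2Cl2, 0 °C → rt; then K2CO3 (cat.), MeOH, rt, under N2
Reagents that add atoms: mCPBA, OOC(=O)c1cccc(Cl)c1
Why: Baeyer–Villiger (Dakin-type) oxidation, in which the electron-rich 2,4,6-trioxygenated aryl group migrates to oxygen, followed by mild methanolysis of the aryl formate; benzyl and MOM ethers are inert to both reagents.

Step 4
Reactants: 5 2,4-bis(benzyloxy)-6-(methoxymethoxy)phenol
Product: 6 1,5-bis(benzyloxy)-2-methoxy-3-(methoxymethoxy)benzene
Conditions: MeI, K2CO3, DMF, rt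
Reagents that add atoms: iodomethane, CI
Why: Williamson O-methylation of the only free phenol installs the future C8 methoxy group between the masked O1 and a benzyloxy group.

Step 5
Reactants: 6 1,5-bis(benzyloxy)-2-methoxy-3-(methoxymethoxy)benzene
Product: 7 3,5-bis(benzyloxy)-2-methoxyphenol
Conditions: HCl (aq., cat.), MeOH/THF, 50 °C
Reagents that add atoms: none
Why: Acid-catalysed acetal exchange with methanol removes the MOM group, while benzyl and methyl aryl ethers survive dilute HCl.

Step 6
Reactants: 8 vanillic acid (4-hydroxy-3-methoxybenzoic acid)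
Product: 9 3-methoxy-4-(pivaloyloxy)benzoic acid
Conditions: PivCl, NaOH, H2O/THF, 0 °C; then HCl (aq.)
Reagents that add atoms: pivaloyl chloride, CC(C)(C)C(Cl)=O
Why: Schotten–Baumann acylation: in cold aqueous NaOH the phenoxide is acylated, any mixed anhydride formed at the carboxylate is hydrolysed back, and the hindered aryl pivalate survives the brief basic exposure.

Step 7
Reactants: 9 3-methoxy-4-(pivaloyloxy)benzoic acid
Product: 11 tert-butyl 3-[3-methoxy-4-(pivaloyloxy)phenyl]-3-oxopropanoate, via acyl Meldrum's acid 10 (not isolated)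
Conditions: Meldrum's acid, EDC·HCl, DMAP, CH2Cl2, 0 °C → rt; then t-BuOH, toluene, 90 °C
Reagents that add atoms: Meldrum's acid, CC1(C)OC(=O)CC(=O)O1; tert-butanol, CC(C)(C)O
Why: Oikawa–Yonemitsu β-keto ester synthesis: carbodiimide-mediated C-acylation of Meldrum's acid, then thermal loss of acetone and CO2 to an acyl ketene that tert-butanol traps; the aryl pivalate is stable to DMAP and to neutral heating.

Step 8
Reactants: 11 tert-butyl 3-[3-methoxy-4-(pivaloyloxy)phenyl]-3-oxopropanoate
Product: 12 tert-butyl 3-[3-methoxy-4-(pivaloyloxy)phenyl]-3-oxo-2-(pivaloyloxy)propanoate (racemic)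
Conditions: PhI(OPiv)2, MeCN, rt
Reagents that add atoms: bis(pivaloyloxy)iodobenzene, CC(C)(C)C(=O)OI(OC(=O)C(C)(C)C)c1ccccc1
Why: α-Acyloxylation of a 1,3-dicarbonyl compound by a trivalent iodine dicarboxylate: the enol attacks iodine and pivalate displaces iodobenzene at C2, giving the racemic α-pivaloyloxy β-keto ester whose stereocentre disappears in step 9.

Step 9
Reactants: 12 tert-butyl 3-[3-methoxy-4-(pivaloyloxy)phenyl]-3-oxo-2-(pivaloyloxy)propanoate
Product: 13 tert-butyl (E)-3-[3-methoxy-4-(pivaloyloxy)phenyl]-2-(pivaloyloxy)-3-(trifluoromethanesulfonyloxy)acrylate (triflate cis to the ester)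
Conditions: NaH, CH2Cl2, 0 °C; then Tf2O, −78 → 0 °C
Reagents that add atoms: triflic anhydride, FC(F)(F)S(=O)(=O)OS(=O)(=O)C(F)(F)F
Why: O-Sulfonylation of the sodium enolate: sodium bridges the enolate oxygen and the ester carbonyl, so the triflate is fixed cis to the ester, and the single C2–H is the only enolisable position.

Step 10
Reactants: 7 3,5-bis(benzyloxy)-2-methoxyphenol; 13 tert-butyl (E)-3-[3-methoxy-4-(pivaloyloxy)phenyl]-2-(pivaloyloxy)-3-(trifluoromethanesulfonyloxy)acrylate
Product: 14 tert-butyl (E)-3-[3,5-bis(benzyloxy)-2-methoxyphenoxy]-3-[3-methoxy-4-(pivaloyloxy)phenyl]-2-(pivaloyloxy)acrylate (aryloxy group cis to the ester)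
Conditions: Cs2CO3, DMF, 0 °C → rt
Reagents that add atoms: none
Why: Nucleophilic vinylic substitution by addition–elimination (the Ruhemann-type route to 3-aryloxyacrylates): the cesium phenoxide adds to C3 of the vinylogous mixed anhydride and triflate leaves from the ester enolate before C2–C3 rotation, so the aryloxy group should take the place of the triflate cis to the ester.

Step 11
Reactants: 14 tert-butyl (E)-3-[3,5-bis(benzyloxy)-2-methoxyphenoxy]-3-[3-methoxy-4-(pivaloyloxy)phenyl]-2-(pivaloyloxy)acrylate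
Product: 15 (E)-3-[3,5-bis(benzyloxy)-2-methoxyphenoxy]-3-[3-methoxy-4-(pivaloyloxy)phenyl]-2-(pivaloyloxy)acrylic acid
Conditions: TFA, CH2Cl2, 0 °C → rt
Reagents that add atoms: none
Why: Acidolysis of the tert-butyl ester with loss of isobutene frees the acid without any nucleophilic base, so the pivalates, benzyl ethers and vinylogous carbonate stay intact; every free ring A carbon is flanked by two oxygens, which shields it from tert-butylation.

Step 12
Reactants: 15 (E)-3-[3,5-bis(benzyloxy)-2-methoxyphenoxy]-3-[3-methoxy-4-(pivaloyloxy)phenyl]-2-(pivaloyloxy)acrylic acid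
Product: 17 5,7-di-O-benzyl-3,4'-di-O-pivaloyl-limocitrin, via mixed trifluoroacetic anhydride 16 (not isolated)
Conditions: TFAA, CH2Cl2, 0 °C → rt
Reagents that add atoms: none
Why: TFAA turns the acid into the mixed anhydride 16, which ionises to an acylium ion whose charge is shared with the C3 aryloxy oxygen and which the E double bond holds cis to the ring A ether; the acyl carbon is attacked by the free ortho carbon of ring A (the future C4a) and proton loss restores the arene. This is the acid-mediated closure of 3-aryloxycinnamic acids to flavones, an intramolecular Friedel–Crafts acylation of the Ruhemann type. Ring C closes as a six-membered ring by exo attack on the digonal acylium carbon, with the arene C4a–C8a bond inside the new ring. No stereocentre is created. The step needs regioselectivity (C4a, not C6 or ring B) and chemoselectivity (ring closure ahead of trifluoroacetylation or debenzylation): the O1 tether reaches only the two ortho carbons, one of which carries the methoxy group, the reacting carbon is activated by O1 and O5 (ortho) and O7 (para), and the E geometry keeps the acyl carbon away from ring B.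

Step 13
Reactants: 17 5,7-bis(benzyloxy)-8-methoxy-2-[3-methoxy-4-(pivaloyloxy)phenyl]-4-oxo-4H-chromen-3-yl pivalate
Product: 18 5,7-dihydroxy-8-methoxy-2-[3-methoxy-4-(pivaloyloxy)phenyl]-4-oxo-4H-chromen-3-yl pivalate
Conditions: H2 (1 atm), 10% Pd/C, EtOAc/THF, rt
Reagents that add atoms: none
Why: Heterogeneous hydrogenolysis cleaves the two benzyl aryl ethers, while the pivalates and the fully substituted C2=C3 bond of the chromone are not reduced under one atmosphere of hydrogen.

Step 14
Reactants: 18 5,7-dihydroxy-8-methoxy-2-[3-methoxy-4-(pivaloyloxy)phenyl]-4-oxo-4H-chromen-3-yl pivalate; 19 prenyl bromide (1-bromo-3-methylbut-2-ene)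
Product: 20 5-hydroxy-8-methoxy-2-[3-methoxy-4-(pivaloyloxy)phenyl]-7-[(3-methylbut-2-en-1-yl)oxy]-4-oxo-4H-chromen-3-yl pivalate
Conditions: K2CO3, acetone, rt
Reagents that add atoms: none
Why: Williamson etherification: the 5-OH is tied up in a hydrogen bond to the C4 carbonyl and is the weaker acid, O3 and O4' are acylated, so only the 7-phenoxide forms and is alkylated by the SN2-reactive allylic bromide.

Step 15
Reactants: 20 5-hydroxy-8-methoxy-2-[3-methoxy-4-(pivaloyloxy)phenyl]-7-[(3-methylbut-2-en-1-yl)oxy]-4-oxo-4H-chromen-3-yl pivalate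
Product: 21 3,5-dihydroxy-2-(4-hydroxy-3-methoxyphenyl)-8-methoxy-7-[(3-methylbut-2-en-1-yl)oxy]-4H-chromen-4-one (target)
Conditions: K2CO3, MeOH/THF, rt, under argon; then HCl (aq.)
Reagents that add atoms: none
Why: Base-mediated transesterification with methanol removes the aryl and the enol pivalate, both activated by their phenoxide-type leaving groups, while the prenyl ether and the chromone are stable to carbonate.

Compound list
1 | 3,5-bis(benzyloxy)phenol | Oc1cc(OCc2ccccc2)cc(OCc2ccccc2)c1 | starting material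
2 | 4,6-bis(benzyloxy)-2-hydroxybenzaldehyde | O=Cc1c(O)cc(OCc2ccccc2)cc1OCc1ccccc1 | intermediate
3 | 2,4-bis(benzyloxy)-6-(methoxymethoxy)benzaldehyde | COCOc1cc(OCc2ccccc2)cc(OCc2ccccc2)c1C=O | intermediate
4 | 2,4-bis(benzyloxy)-6-(methoxymethoxy)phenyl formate | COCOc1cc(OCc2ccccc2)cc(OCc2ccccc2)c1OC=O | intermediate (not isolated)
5 | 2,4-bis(benzyloxy)-6-(methoxymethoxy)phenol | COCOc1cc(OCc2ccccc2)cc(OCc2ccccc2)c1O | intermediate
6 | 1,5-bis(benzyloxy)-2-methoxy-3-(methoxymethoxy)benzene | COCOc1cc(OCc2ccccc2)cc(OCc2ccccc2)c1OC | intermediate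
7 | 3,5-bis(benzyloxy)-2-methoxyphenol | COc1c(O)cc(OCc2ccccc2)cc1OCc1ccccc1 | intermediate
8 | vanillic acid (4-hydroxy-3-methoxybenzoic acid) | COc1cc(C(=O)O)ccc1O | starting material
9 | 3-methoxy-4-(pivaloyloxy)benzoic acid | COc1cc(C(=O)O)ccc1OC(=O)C(C)(C)C | intermediate
10 | 5-{hydroxy[3-methoxy-4-(pivaloyloxy)phenyl]methylidene}-2,2-dimethyl-1,3-dioxane-4,6-dione (acyl Meldrum's acid) | COc1cc(C(O)=C2C(=O)OC(C)(C)OC2=O)ccc1OC(=O)C(C)(C)C | intermediate (not isolated)
11 | tert-butyl 3-[3-methoxy-4-(pivaloyloxy)phenyl]-3-oxopropanoate | COc1cc(C(=O)CC(=O)OC(C)(C)C)ccc1OC(=O)C(C)(C)C | intermediate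
12 | tert-butyl 3-[3-methoxy-4-(pivaloyloxy)phenyl]-3-oxo-2-(pivaloyloxy)propanoate, racemic | COc1cc(C(=O)C(OC(=O)C(C)(C)C)C(=O)OC(C)(C)C)ccc1OC(=O)C(C)(C)C | intermediate
13 | tert-butyl (E)-3-[3-methoxy-4-(pivaloyloxy)phenyl]-2-(pivaloyloxy)-3-(trifluoromethanesulfonyloxy)acrylate | CC(C)(C)OC(=O)/C(OC(=O)C(C)(C)C)=C(\OS(=O)(=O)C(F)(F)F)c1ccc(OC(=O)C(C)(C)C)c(OC)c1 | intermediate
14 | tert-butyl (E)-3-[3,5-bis(benzyloxy)-2-methoxyphenoxy]-3-[3-methoxy-4-(pivaloyloxy)phenyl]-2-(pivaloyloxy)acrylate | CC(C)(C)OC(=O)/C(OC(=O)C(C)(C)C)=C(\Oc1cc(OCc2ccccc2)cc(OCc2ccccc2)c1OC)c1ccc(OC(=O)C(C)(C)C)c(OC)c1 | intermediate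
15 | (E)-3-[3,5-bis(benzyloxy)-2-methoxyphenoxy]-3-[3-methoxy-4-(pivaloyloxy)phenyl]-2-(pivaloyloxy)acrylic acid | OC(=O)/C(OC(=O)C(C)(C)C)=C(\Oc1cc(OCc2ccccc2)cc(OCc2ccccc2)c1OC)c1ccc(OC(=O)C(C)(C)C)c(OC)c1 | intermediate
16 | mixed anhydride of 15 with trifluoroacetic acid, E | O=C(OC(=O)C(F)(F)F)/C(OC(=O)C(C)(C)C)=C(\Oc1cc(OCc2ccccc2)cc(OCc2ccccc2)c1OC)c1ccc(OC(=O)C(C)(C)C)c(OC)c1 | intermediate (not isolated)
17 | 5,7-bis(benzyloxy)-8-methoxy-2-[3-methoxy-4-(pivaloyloxy)phenyl]-4-oxo-4H-chromen-3-yl pivalate (5,7-di-O-benzyl-3,4'-di-O-pivaloyl-limocitrin) | COc1cc(-c2oc3c(OC)c(OCc4ccccc4)cc(OCc4ccccc4)c3c(=O)c2OC(=O)C(C)(C)C)ccc1OC(=O)C(C)(C)C | intermediate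
18 | 5,7-dihydroxy-8-methoxy-2-[3-methoxy-4-(pivaloyloxy)phenyl]-4-oxo-4H-chromen-3-yl pivalate | COc1cc(-c2oc3c(OC)c(O)cc(O)c3c(=O)c2OC(=O)C(C)(C)C)ccc1OC(=O)C(C)(C)C | intermediate
19 | prenyl bromide (1-bromo-3-methylbut-2-ene) | CC(C)=CCBr | starting material
20 | 5-hydroxy-8-methoxy-2-[3-methoxy-4-(pivaloyloxy)phenyl]-7-[(3-methylbut-2-en-1-yl)oxy]-4-oxo-4H-chromen-3-yl pivalate | COc1cc(-c2oc3c(OC)c(OCC=C(C)C)cc(O)c3c(=O)c2OC(=O)C(C)(C)C)ccc1OC(=O)C(C)(C)C | intermediate
21 | 3,5-dihydroxy-2-(4-hydroxy-3-methoxyphenyl)-8-methoxy-7-[(3-methylbut-2-en-1-yl)oxy]-4H-chromen-4-one | COc1cc(-c2oc3c(OC)c(OCC=C(C)C)cc(O)c3c(=O)c2O)ccc1O | target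

Total step count: 15.
Longest linear sequence: 11 steps (steps 1–5 and 10–15, from 1). The ring B branch (steps 6–9) joins at step 10.

Steps most likely to fail

Step 12 (ring closure). What may go wrong: intermolecular trifluoroacetylation of the electron-rich ring A, acid-induced loss of benzyl groups, or isomerisation of the double bond followed by closure of the acyl group onto ring B. The fallback builds ring C from the other side by a Baker–Venkataraman sequence and oxidises C3 afterwards. It sets out from 7 (with acid 9) and comes back to the route at 17. Phenol 7 would be C-acetylated ortho to the hydroxyl (Ac2O, BF3·OEt2) to 1-[4,6-bis(benzyloxy)-2-hydroxy-3-methoxyphenyl]ethan-1-one F1. Esterification with 9 (EDC, DMAP) should give 2-acetyl-3,5-bis(benzyloxy)-6-methoxyphenyl 3-methoxy-4-(pivaloyloxy)benzoate F2. Acyl transfer with LiHMDS in THF should give 1-[4,6-bis(benzyloxy)-2-hydroxy-3-methoxyphenyl]-3-[3-methoxy-4-(pivaloyloxy)phenyl]propane-1,3-dione F3. Cyclodehydration (p-TsOH, toluene, 80 °C) should give the flavone 4-[5,7-bis(benzyloxy)-8-methoxy-4-oxo-4H-chromen-2-yl]-2-methoxyphenyl pivalate F4. Dimethyldioxirane in acetone/CH2Cl2 should epoxidise C2–C3 to the racemic 2,3-epoxide of that flavone F5, which p-TsOH should open to the flavonol 4-[5,7-bis(benzyloxy)-3-hydroxy-8-methoxy-4-oxo-4H-chromen-2-yl]-2-methoxyphenyl pivalate F6. Pivaloylation of the 3-hydroxyl (PivCl, Et3N, DMAP) then gives 17.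

Step 10 (vinylic substitution). What may go wrong: attack of the phenoxide at the sulfonyl sulfur (triflyl transfer back to the β-keto ester enolate), slow addition to the crowded tetrasubstituted alkene, or loss of the double-bond geometry by rotation in the intermediate enolate. The fallback replaces addition–elimination by a C–O cross-coupling under zerovalent palladium catalysis. It sets out from 7 and 13 and comes back at 14. With Pd2(dba)3, 2-(di-tert-butylphosphino)biphenyl and K3PO4 in toluene at 80 °C, oxidative addition into the vinyl C–OTf bond and reductive elimination of the vinyl–aryloxy bond should proceed with retention of geometry; no new compound is made (F0).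

Step 9 (enol triflate). What may go wrong: oxygen-to-oxygen migration of the pivaloyl group within the enolate, sulfonylation at carbon, or formation of the wrong enol geometry. The fallback avoids the metal enolate and the sulfonate. It sets out from 12 and comes back at 14. Deoxychlorination of the enol form with Ph3PCl2 (from PPh3 and C2Cl6) and Et3N in CH2Cl2 should give tert-butyl 3-chloro-3-[3-methoxy-4-(pivaloyloxy)phenyl]-2-(pivaloyloxy)acrylate F7 as a mixture of geometric isomers. Displacement of the vinylic chloride by the phenoxide of 7 (Cs2CO3, DMF, 40 °C) is the classical Ruhemann-type preparation of 3-aryloxyacrylates and should give 14, the E isomer being separated by chromatography.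

Further compounds
F1 | step 12 | 1-[4,6-bis(benzyloxy)-2-hydroxy-3-methoxyphenyl]ethan-1-one | CC(=O)c1c(O)c(OC)c(OCc2ccccc2)cc1OCc1ccccc1
F2 | step 12 | 2-acetyl-3,5-bis(benzyloxy)-6-methoxyphenyl 3-methoxy-4-(pivaloyloxy)benzoate | CC(=O)c1c(OC(=O)c2ccc(OC(=O)C(C)(C)C)c(OC)c2)c(OC)c(OCc2ccccc2)cc1OCc1ccccc1
F3 | step 12 | 1-[4,6-bis(benzyloxy)-2-hydroxy-3-methoxyphenyl]-3-[3-methoxy-4-(pivaloyloxy)phenyl]propane-1,3-dione | COc1cc(C(=O)CC(=O)c2c(O)c(OC)c(OCc3ccccc3)cc2OCc2ccccc2)ccc1OC(=O)C(C)(C)C
F4 | step 12 | 4-[5,7-bis(benzyloxy)-8-methoxy-4-oxo-4H-chromen-2-yl]-2-methoxyphenyl pivalate | COc1cc(-c2cc(=O)c3c(OCc4ccccc4)cc(OCc4ccccc4)c(OC)c3o2)ccc1OC(=O)C(C)(C)C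
F5 | step 12 | 2,3-epoxide of F4 (2,3-epoxy-5,7-bis(benzyloxy)-8-methoxy-2-[3-methoxy-4-(pivaloyloxy)phenyl]chroman-4-one), racemic | COc1cc(C23OC2C(=O)c2c(OCc4ccccc4)cc(OCc4ccccc4)c(OC)c2O3)ccc1OC(=O)C(C)(C)C
F6 | step 12 | 4-[5,7-bis(benzyloxy)-3-hydroxy-8-methoxy-4-oxo-4H-chromen-2-yl]-2-methoxyphenyl pivalate | COc1cc(-c2oc3c(OC)c(OCc4ccccc4)cc(OCc4ccccc4)c3c(=O)c2O)ccc1OC(=O)C(C)(C)C
F0 | step 10 | none | none
F7 | step 9 | tert-butyl 3-chloro-3-[3-methoxy-4-(pivaloyloxy)phenyl]-2-(pivaloyloxy)acrylate, mixture of E and Z | COc1cc(C(Cl)=C(OC(=O)C(C)(C)C)C(=O)OC(C)(C)C)ccc1OC(=O)C(C)(C)C
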